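Peruvinide C is cut at the depside ester into a ring A acyl donor and a ring B phenol. Ring A bears oxygen at C2 and C4 and carbon at C1 and C6, the alternating pattern of a tetraketide, so the arene is made by forging its C1–C6 bond in an aldol cycloaromatization. In one operation a 1,3-diketone chain hanging from a 1,3-dioxin-4-one becomes the benzene ring, with carboxyl and C2 oxygen locked in an acetonide and the C4 hydroxyl free. The precursor is 6-(2,4-dioxoheptyl)-2,2-dimethyl-1,3-dioxin-4-one, a latent 3,5,7-trioxodecanoic acid. O-Methylation, acyl transfer to a ketal-protected pentenylpyrogallol and one hydrogenation complete the synthesis.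

Key step: step 4

Remark on the chemistry: olefin 14 (and hence 15 and 16) is expected as a Z-rich mixture of geometric isomers; the Z isomer is drawn, both isomers converge in the hydrogenation of step 9, and carbinol 9 is racemic.

Step 1
Reactants: 1 butanoyl chloride
Product: 2 N-methoxy-N-methylbutanamide
Conditions: MeNH(OMe)·HCl, Et3N (2.2 equiv), CH2Cl2, 0 °C to rt
Reagents that add atoms: N,O-dimethylhydroxylamine hydrochloride, CNOC.Cl
Why: Nucleophilic acyl substitution (Weinreb amide formation), in which the hydroxylamine freed by Et3N is N-acylated by the acid chloride to give a butanoyl donor that can transfer its acyl group only once.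

Step 2
Reactants: 3 2,2,6-trimethyl-4H-1,3-dioxin-4-one; 4 acetyl chloride
Product: 6 2,2-dimethyl-6-(2-oxopropyl)-4H-1,3-dioxin-4-one, via lithium dienolate 5 (not isolated)
Conditions: LiN(SiMe3)2, THF, −78 °C; AcCl (0.5 equiv), −78 °C; then 1 M HCl
Reagents that add atoms: none
Why: Vinylogous Claisen-type C-acylation, in which the amide base removes a proton from the C6 methyl group and dienolate 5 is acylated at its exocyclic carbon by the acid chloride; the dienolate is used in twofold excess because the more acidic product consumes one equivalent.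

Step 3
Reactants: 6 2,2-dimethyl-6-(2-oxopropyl)-4H-1,3-dioxin-4-one; 2 N-methoxy-N-methylbutanamide
Product: 8 6-(2,4-dioxoheptyl)-2,2-dimethyl-4H-1,3-dioxin-4-one, via dilithium dianion 7 (not isolated)
Conditions: LiN(iPr)2 (2.2 equiv), THF, −78 °C; then 2, −78 to −20 °C; 1 M HCl
Reagents that add atoms: none
Why: Crossed Claisen condensation of a dicarbonyl-type dianion (Huckin–Weiler reactivity), in which the less stabilised terminal carbanion is the nucleophilic site and the Weinreb amide forms a chelated tetrahedral adduct that collapses to the ketone only on acidic quench, so double addition should not occur.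

Step 4
Reactants: 8 6-(2,4-dioxoheptyl)-2,2-dimethyl-4H-1,3-dioxin-4-one
Product: 10 7-hydroxy-2,2-dimethyl-5-propyl-4H-1,3-benzodioxin-4-one, via aldol carbinol 9 (not isolated)
Conditions: Et3N (3 equiv), CH2Cl2, rt
Reagents that add atoms: none
Why: Et3N reversibly removes a proton from the methylene flanked by the dioxinone and the nearer ketone, giving a vinylogous enolate that is nucleophilic at dioxinone C5; C5 adds to the terminal propyl ketone, carbinol 9 loses water by an E1cB pathway and the remaining ring ketone enolises to the phenol. The closest known reaction type is the amine-mediated aldol cycloaromatization of diketo-dioxinones to acetonide-protected resorcylates, a laboratory version of polyketide folding. The one ring closed is the six-membered carbocycle, formed in a 6-(enolexo)-exo-trig mode through the new bond between ring A C1 (dioxinone C5) and ring A C6 (the former ketone carbon). No stereocentre is set, because the carbinol centre of 9 is erased on aromatization. The step needs carbon-selective aldol closure onto the distal ketone instead of lactonisation to a pyranone or Claisen closure onto the carboxyl, and the dioxinone secures this by keeping the carboxyl locked as a cyclic acetal ester that cannot act as an acylating centre under amine base, while attack on the nearer ketone would give a four-membered ring. The same lock leaves the C2 oxygen inside the acetonide and only the C4 oxygen (position 7 of 10) as a free hydroxyl.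

Step 5
Reactants: 10 7-hydroxy-2,2-dimethyl-5-propyl-4H-1,3-benzodioxin-4-one
Product: 11 7-methoxy-2,2-dimethyl-5-propyl-4H-1,3-benzodioxin-4-one
Conditions: MeI, K2CO3, acetone, reflux
Reagents that add atoms: iodomethane, CI
Why: Williamson ether synthesis, unambiguous because the 7-hydroxyl is the only acidic group while the other ring A oxygen is held in the acetonide.

Step 6
Reactants: 12 3,4,5-trihydroxybenzaldehyde
Product: 13 7-hydroxy-2,2-diphenyl-1,3-benzodioxole-5-carbaldehyde
Conditions: Ph2CCl2 (1.3 equiv), Ph2O, 175 °C
Reagents that add atoms: dichlorodiphenylmethane, ClC(Cl)(c1ccccc1)c1ccccc1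
Why: Ketalisation of a catechol unit by a geminal dichloride (double substitution with loss of HCl), in which only adjacent oxygens can be bridged and the two adjacent pairs of the symmetrical triol are equivalent, so a single ketal with one free outer hydroxyl should result.

Step 7
Reactants: 13 7-hydroxy-2,2-diphenyl-1,3-benzodioxole-5-carbaldehyde
Product: 14 6-[(Z)-pent-1-en-1-yl]-2,2-diphenyl-1,3-benzodioxol-4-ol
Conditions: BuPPh3Br (1.5 equiv), NaN(SiMe3)2 (2.6 equiv), THF, 0 °C; then 13, 0 °C to rt; aq. NH4Cl
Reagents that add atoms: butyltriphenylphosphonium bromide, CCCC[P+](c1ccccc1)(c1ccccc1)c1ccccc1.[Br-]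
Why: Wittig olefination with a nonstabilised ylide, in which the extra base holds the phenol as its sodium salt (meta to the formyl group, so the aldehyde stays electrophilic) and kinetic oxaphosphetane formation should favour the Z olefin, whose geometry is irrelevant because the double bond is saturated in step 9.

Step 8
Reactants: 14 6-[(Z)-pent-1-en-1-yl]-2,2-diphenyl-1,3-benzodioxol-4-ol; 11 7-methoxy-2,2-dimethyl-5-propyl-4H-1,3-benzodioxin-4-one
Product: 16 6-[(Z)-pent-1-en-1-yl]-2,2-diphenyl-1,3-benzodioxol-4-yl 2-hydroxy-4-methoxy-6-propylbenzoate, via sodium aryloxide 15 (not isolated)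
Conditions: NaH (1.1 equiv), DMF–THF, 0 °C; then 11, rt to 50 °C; cold 0.5 M HCl
Reagents that add atoms: none
Why: Addition–elimination acyl transfer (transesterification of the benzodioxinone), in which the aryloxide adds to the dioxinone carbonyl and the expelled hemiketal oxide sheds acetone to leave the hydrogen-bonded ring A phenoxide, which makes the opening irreversible, while the ketal on ring B leaves a single nucleophilic oxygen.

Step 9
Reactants: 16 6-[(Z)-pent-1-en-1-yl]-2,2-diphenyl-1,3-benzodioxol-4-yl 2-hydroxy-4-methoxy-6-propylbenzoate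
Product: 18 Peruvinide C, via saturated ketal depside 17 (not isolated)
Conditions: H2 (1 atm), Pd(OH)2/C, EtOAc–THF, rt
Reagents that add atoms: none
Why: Heterogeneous catalytic hydrogenation saturates the styrenyl double bond and then hydrogenolyses the two benzhydrylic C–O bonds of the diphenylmethylene ketal, under neutral conditions that should spare the hindered aryl ester and the aryl methyl ether and give no base-induced acyl migration on the freed catechol.

Compound list
1 | butanoyl chloride | CCCC(=O)Cl | starting material
2 | N-methoxy-N-methylbutanamide | CCCC(=O)N(C)OC | intermediate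
3 | 2,2,6-trimethyl-4H-1,3-dioxin-4-one | CC1=CC(=O)OC(C)(C)O1 | starting material
4 | acetyl chloride | CC(=O)Cl | starting material
5 | lithium 2,2-dimethyl-6-methylidene-6H-1,3-dioxin-4-olate (lithium dienolate of 3) | C=C1C=C(O[Li])OC(C)(C)O1 | intermediate
6 | 2,2-dimethyl-6-(2-oxopropyl)-4H-1,3-dioxin-4-one | CC(=O)CC1=CC(=O)OC(C)(C)O1 | intermediate
7 | dilithium dianion of 6 (bis-enolate, terminal methyl and internal methylene deprotonated; exocyclic geometry undefined) | C=C(O[Li])C=C1C=C(O[Li])OC(C)(C)O1 | intermediate
8 | 6-(2,4-dioxoheptyl)-2,2-dimethyl-4H-1,3-dioxin-4-one | CCCC(=O)CC(=O)CC1=CC(=O)OC(C)(C)O1 | intermediate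
9 | 5-hydroxy-2,2-dimethyl-5-propyl-5,6-dihydro-4H-1,3-benzodioxine-4,7(8H)-dione (racemic) | CCCC1(O)CC(=O)CC2=C1C(=O)OC(C)(C)O2 | intermediate
10 | 7-hydroxy-2,2-dimethyl-5-propyl-4H-1,3-benzodioxin-4-one | CCCc1cc(O)cc2OC(C)(C)OC(=O)c12 | intermediate
11 | 7-methoxy-2,2-dimethyl-5-propyl-4H-1,3-benzodioxin-4-one | CCCc1cc(OC)cc2OC(C)(C)OC(=O)c12 | intermediate
12 | 3,4,5-trihydroxybenzaldehyde | O=Cc1cc(O)c(O)c(O)c1 | starting material
13 | 7-hydroxy-2,2-diphenyl-1,3-benzodioxole-5-carbaldehyde | O=Cc1cc(O)c2OC(c3ccccc3)(c3ccccc3)Oc2c1 | intermediate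
14 | 6-[(Z)-pent-1-en-1-yl]-2,2-diphenyl-1,3-benzodioxol-4-ol | CCC/C=C\c1cc(O)c2OC(c3ccccc3)(c3ccccc3)Oc2c1 | intermediate
15 | sodium 6-[(Z)-pent-1-en-1-yl]-2,2-diphenyl-1,3-benzodioxol-4-olate | CCC/C=C\c1cc([O-])c2OC(c3ccccc3)(c3ccccc3)Oc2c1.[Na+] | intermediate
16 | 6-[(Z)-pent-1-en-1-yl]-2,2-diphenyl-1,3-benzodioxol-4-yl 2-hydroxy-4-methoxy-6-propylbenzoate | CCCc1cc(OC)cc(O)c1C(=O)Oc1cc(/C=C\CCC)cc2OC(c3ccccc3)(c3ccccc3)Oc12 | intermediate
17 | 6-pentyl-2,2-diphenyl-1,3-benzodioxol-4-yl 2-hydroxy-4-methoxy-6-propylbenzoate | CCCCCc1cc(OC(=O)c2c(O)cc(OC)cc2CCC)c2OC(c3ccccc3)(c3ccccc3)Oc2c1 | intermediate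
18 | Peruvinide C (2,3-dihydroxy-5-pentylphenyl 2-hydroxy-4-methoxy-6-propylbenzoate) | CCCCCc1cc(O)c(O)c(OC(=O)c2c(O)cc(OC)cc2CCC)c1 | target

Total step count: 9. Longest linear sequence: 6 steps (steps 2, 3, 4, 5, 8 and 9, from 3 to 18).

Steps most likely to fail

Step 4. The aldol adduct may stall before dehydration, or the polycarbonyl chain may degrade under the amine before the carbocycle closes. The fallback sets out from 8 and comes back at 10. Compound 8 is heated in toluene at 110 °C with benzyl alcohol, so that retro-[4+2] loss of acetone gives an acylketene that is trapped as benzyl 3,5,7-trioxodecanoate F1. This open-chain triketo ester is cyclised and aromatised by the classical aldol route (K2CO3, iPrOH, rt; then HCl in MeOH) to benzyl 2,4-dihydroxy-6-propylbenzoate F2. Hydrogenolysis (H2, Pd/C, EtOAc) should give 2,4-dihydroxy-6-propylbenzoic acid F3, which is closed to the acetonide 10 with acetone, (CF3CO)2O and CF3CO2H.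

Step 3. Proton transfer from the amide or from the forming diketone to the dianion, or acylation at the internal carbon or on oxygen, may erode conversion. The fallback sets out from 6 and comes back at 8. Dianion 7 is generated as before and added to butanal at −78 °C in an aldol reaction to give racemic 6-(4-hydroxy-2-oxoheptyl)-2,2-dimethyl-4H-1,3-dioxin-4-one F4. This secondary alcohol is oxidised with Dess–Martin periodinane (CH2Cl2, rt) to diketone 8.

Step 8. Addition of the weakly nucleophilic aryloxide to the carbonyl flanked by the propyl group may be slow, so that hydrolysis of the dioxinone by adventitious hydroxide competes. The fallback sets out from 11 and comes back at 16. Compound 11 is saponified (KOH, aqueous DMSO, 60 °C; cold acidification) to 2-hydroxy-4-methoxy-6-propylbenzoic acid F5. This acid, whose ortho hydroxyl is hydrogen-bonded and poorly nucleophilic, is esterified with phenol 14 by carbodiimide activation (dicyclohexylcarbodiimide, catalytic 4-dimethylaminopyridine, CH2Cl2, rt) to give 16.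

Further compounds
F1 | step 4 | benzyl 3,5,7-trioxodecanoate | CCCC(=O)CC(=O)CC(=O)CC(=O)OCc1ccccc1
F2 | step 4 | benzyl 2,4-dihydroxy-6-propylbenzoate | CCCc1cc(O)cc(O)c1C(=O)OCc1ccccc1
F3 | step 4 | 2,4-dihydroxy-6-propylbenzoic acid | CCCc1cc(O)cc(O)c1C(=O)O
F4 | step 3 | 6-(4-hydroxy-2-oxoheptyl)-2,2-dimethyl-4H-1,3-dioxin-4-one (racemic) | CCCC(O)CC(=O)CC1=CC(=O)OC(C)(C)O1
F5 | step 8 | 2-hydroxy-4-methoxy-6-propylbenzoic acid | CCCc1cc(OC)cc(O)c1C(=O)O
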